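## Retrosynthetic overview
1. Acid 23 comes from methyl ester 21. The C3–CH2CO2Me bond comes from peroxycarbenium ion 20 (made from peroxyhemiketal 17) and silyl ketene acetal 18 under a chiral counteranion, which sets C3.
2. The only ring, the 1,2-dioxolane, is made in one operation by two C–O bonds. Asymmetric conjugate hydroperoxidation of E-enone 14 with H2O2 forms C5–O and sets C5, then hemiketalisation forms C3–O.
3. Enone 14 comes from methyl ketone 10 by propynyl addition and Meyer–Schuster rearrangement.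
4. Ketone 10 comes from copper-catalysed asymmetric conjugate addition of Grignard reagent 8 to pent-3-en-2-one, which sets C7.
5. Bromide 6 comes from 8-bromooct-1-ene by cross-metathesis with crotonaldehyde and Horner–Wadsworth–Emmons olefination with diethyl benzylphosphonate.

Assumption: the target is read as the (3R,5R)-dioxolane with the two ring methyl groups cis, an (R)-methine in the chain and both alkenes E. Where the sense of induction of a chiral catalyst cannot be known beforehand, the named antipode is the working choice and its mirror image or pseudoenantiomer is equally available.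

## Route

**Step 1**
Reactants: 1 8-bromooct-1-ene; 2 (E)-but-2-enal (crotonaldehyde)
Product: 3 (E)-9-bromonon-2-enal
Conditions: second-generation Hoveyda–Grubbs catalyst (2 mol %), 2 (3 equiv), CH2Cl2, 40 °C
Reagents that add atoms: crotonaldehyde (2), C/C=C/C=O
Why: Olefin cross-metathesis of a terminal alkene with an electron-poor enal is selective for the E cross product, and loss of propene drives it.

**Step 2**
Reactants: 3 (E)-9-bromonon-2-enal; 4 diethyl benzylphosphonate
Product: 6 (1E,3E)-10-bromo-1-phenyldeca-1,3-diene, via potassium phosphonate carbanion 5 (not isolated)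
Conditions: 4, KOtBu, THF, 0 °C; then 3, 0 °C to rt
Reagents that add atoms: diethyl benzylphosphonate (4), CCOP(=O)(Cc1ccccc1)OCC
Why: Horner–Wadsworth–Emmons olefination with a benzylic phosphonate gives the new styryl alkene E, and the preformed carbanion adds to the aldehyde much faster than it displaces the primary bromide.

**Step 3**
Reactants: 6 (1E,3E)-10-bromo-1-phenyldeca-1,3-diene; 7 (E)-pent-3-en-2-one
Product: 10 (4R,11E,13E)-4-methyl-14-phenyltetradeca-11,13-dien-2-one, via Grignard reagent 8 (not isolated), via magnesium enolate 9 (not isolated)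
Conditions: Mg, Et2O, reflux; then CuBr·SMe2 (5 mol %), (S)-1-[(Rp)-2-(diphenylphosphino)ferrocenyl]ethyldicyclohexylphosphine (6 mol %), 7, t-BuOMe, −75 °C; aq NH4Cl
Reagents that add atoms: (E)-pent-3-en-2-one (7), C/C=C/C(C)=O
Why: Copper-catalysed asymmetric conjugate addition of a linear alkyl Grignard reagent to a linear enone, in which the ferrocenyl diphosphine directs the alkyl group to the Si face of C4 of 7 and sets the chain methine (C7 of the target) as R.

**Step 4**
Reactants: 10 (4R,11E,13E)-4-methyl-14-phenyltetradeca-11,13-dien-2-one; 11 prop-1-ynylmagnesium bromide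
Product: 13 (6R,13E,15E)-4,6-dimethyl-16-phenylhexadeca-13,15-dien-2-yn-4-ol (both C4 epimers), via magnesium alkoxide 12 (not isolated)
Conditions: 11 (0.5 M in THF), THF, 0 °C to rt; aq NH4Cl
Reagents that add atoms: prop-1-ynylmagnesium bromide (11), CC#C[Mg]Br
Why: This is a 1,2-addition of an alkynyl Grignard reagent to a methyl ketone, and the new carbinol centre is erased in the next step, so its configuration does not matter.

**Step 5**
Reactants: 13 (6R,13E,15E)-4,6-dimethyl-16-phenylhexadeca-13,15-dien-2-yn-4-ol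
Product: 14 (3E,6R,13E,15E)-4,6-dimethyl-16-phenylhexadeca-3,13,15-trien-2-one
Conditions: Ph3PAuNTf2 (2 mol %), 4-MeOC6H4B(OH)2 (20 mol %), toluene, rt; E isomer isolated by chromatography
Reagents that add atoms: none
Why: The gold-catalysed Meyer–Schuster rearrangement moves the tertiary propargylic oxygen 1,3 to give the methyl enone under nearly neutral conditions that spare the diene and C6, with the E isomer (chain trans to acetyl) favoured.

**Step 6**
Reactants: 14 (3E,6R,13E,15E)-4,6-dimethyl-16-phenylhexadeca-3,13,15-trien-2-one; 15 hydrogen peroxide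
Product: 17 (5R)-3,5-dimethyl-5-[(2R,9E,11E)-2-methyl-12-phenyldodeca-9,11-dien-1-yl]-1,2-dioxolan-3-ol (both C3 anomers), via hydroperoxy ketone 16 (not isolated)
Conditions: 9-amino(9-deoxy)epiquinine (10 mol %), Cl3CCO2H (20 mol %), 50 % aq H2O2 (3 equiv), 1,4-dioxane, 30 °C
Reagents that add atoms: hydrogen peroxide (15), OO
Why: Proposed new method: the cinchona primary amine condenses with 14 to an iminium ion whose protonated quinuclidine hydrogen-bonds H2O2 and delivers it to the Re face of the fully substituted β-carbon, forming the tertiary C5–O bond as R under catalyst control (C7 is too remote to interfere); in the acidic buffer enamine protonation and hydrolysis outrun epoxide closure, and ring closure of 16 to hemiketal 17 (second C–O bond) pulls the reversible addition forward, as the uncatalysed conversion of mesityl oxide and H2O2 into its dioxolanol shows is thermodynamically possible, while the electron-rich phenyldiene is inert to a nucleophilic oxidant; the closest known reaction type is the cinchona-amine-catalysed asymmetric hydroperoxidation of β-monosubstituted acyclic enones and epoxidation of β-substituted cyclic enones, which has not been shown on acyclic β,β-disubstituted enones.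

**Step 7**
Reactants: 17 (5R)-3,5-dimethyl-5-[(2R,9E,11E)-2-methyl-12-phenyldodeca-9,11-dien-1-yl]-1,2-dioxolan-3-ol; 18 1-(tert-butyldimethylsilyloxy)-1-methoxyethene
Product: 21 methyl 2-[(3R,5R)-3,5-dimethyl-5-[(2R,9E,11E)-2-methyl-12-phenyldodeca-9,11-dien-1-yl]-1,2-dioxolan-3-yl]acetate, via silyl peroxyketal 19 (not isolated), via peroxycarbenium ion 20 (not isolated)
Conditions: 18 (2.5 equiv), (S,S)-IDPi (imidodiphosphorimidate acid from two 3,3'-diaryl-BINOL units, N-triflyl groups; 3 mol %), Et2O, −78 °C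
Reagents that add atoms: 1-(tert-butyldimethylsilyloxy)-1-methoxyethene (18), C=C(OC)O[Si](C)(C)C(C)(C)C
Why: Proposed new method: 18 silylates the acid to a silylium/IDPi ion pair that first caps the hemiketal OH (19) and then abstracts the silyloxy group to give planar cation 20 held in the confined chiral anion, so the second equivalent of 18 attacks only the face syn to the C5 alkyl chain, overriding the weak methyl-versus-CH2R substrate bias and setting C3 as R with the ring methyl groups cis; the closest known reaction types are the unselective Lewis acid displacement of 3-alkoxy-1,2-dioxolanes by silyl ketene acetals (Mukaiyama type) and the silylium counteranion-directed addition of silyl ketene acetals to cyclic aliphatic oxocarbenium ions, neither shown for peroxycarbenium ions or quaternary centres.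

**Step 8**
Reactants: 21 methyl 2-[(3R,5R)-3,5-dimethyl-5-[(2R,9E,11E)-2-methyl-12-phenyldodeca-9,11-dien-1-yl]-1,2-dioxolan-3-yl]acetate
Product: 23 2-[(3R,5R)-3,5-dimethyl-5-[(2R,9E,11E)-2-methyl-12-phenyldodeca-9,11-dien-1-yl]-1,2-dioxolan-3-yl]acetic acid (target), via lithium carboxylate 22 (not isolated)
Conditions: LiOH, THF/H2O, 0 °C to rt; then 1 M HCl to pH 3
Reagents that add atoms: lithium hydroxide, [Li+].[OH-]
Why: Cold saponification leaves the fully substituted dialkyl peroxide intact, and the carboxylate formed is too poor an acceptor for retro-Michael opening, so C3 is not scrambled.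

## Compound list
1 | 8-bromooct-1-ene | C=CCCCCCCBr | starting material
2 | (E)-but-2-enal | C/C=C/C=O | starting material
3 | (E)-9-bromonon-2-enal | O=C/C=C/CCCCCCBr | intermediate
4 | diethyl benzylphosphonate | CCOP(=O)(Cc1ccccc1)OCC | starting material
5 | potassium salt of the diethyl benzylphosphonate carbanion | CCOP(=O)([CH-]c1ccccc1)OCC.[K+] | intermediate
6 | (1E,3E)-10-bromo-1-phenyldeca-1,3-diene | BrCCCCCC/C=C/C=C/c1ccccc1 | intermediate
7 | (E)-pent-3-en-2-one | C/C=C/C(C)=O | starting material
8 | [(7E,9E)-10-phenyldeca-7,9-dien-1-yl]magnesium bromide | Br[Mg]CCCCCC/C=C/C=C/c1ccccc1 | intermediate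
9 | bromomagnesium enolate of ketone 10 (C2=C3 enolate) | C[C@H](CCCCCC/C=C/C=C/c1ccccc1)C=C(C)O[Mg]Br | intermediate
10 | (4R,11E,13E)-4-methyl-14-phenyltetradeca-11,13-dien-2-one | C[C@H](CCCCCC/C=C/C=C/c1ccccc1)CC(C)=O | intermediate
11 | prop-1-ynylmagnesium bromide | CC#C[Mg]Br | starting material
12 | bromomagnesium alkoxide of alcohol 13 | C[C@H](CCCCCC/C=C/C=C/c1ccccc1)CC(C)(O[Mg]Br)C#CC | intermediate
13 | (6R,13E,15E)-4,6-dimethyl-16-phenylhexadeca-13,15-dien-2-yn-4-ol (C4 epimers) | C[C@H](CCCCCC/C=C/C=C/c1ccccc1)CC(C)(O)C#CC | intermediate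
14 | (3E,6R,13E,15E)-4,6-dimethyl-16-phenylhexadeca-3,13,15-trien-2-one | C[C@H](CCCCCC/C=C/C=C/c1ccccc1)C/C(C)=C/C(C)=O | intermediate
15 | hydrogen peroxide | OO | starting material
16 | (4R,6R,13E,15E)-4-hydroperoxy-4,6-dimethyl-16-phenylhexadeca-13,15-dien-2-one | C[C@H](CCCCCC/C=C/C=C/c1ccccc1)C[C@](OO)(C)CC(C)=O | intermediate
17 | (5R)-3,5-dimethyl-5-[(2R,9E,11E)-2-methyl-12-phenyldodeca-9,11-dien-1-yl]-1,2-dioxolan-3-ol (C3 anomers) | C[C@H](CCCCCC/C=C/C=C/c1ccccc1)C[C@]1(C)CC(C)(O)OO1 | intermediate
18 | 1-(tert-butyldimethylsilyloxy)-1-methoxyethene | C=C(OC)O[Si](C)(C)C(C)(C)C | starting material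
19 | (5R)-3-(tert-butyldimethylsilyloxy)-3,5-dimethyl-5-[(2R,9E,11E)-2-methyl-12-phenyldodeca-9,11-dien-1-yl]-1,2-dioxolane | C[C@H](CCCCCC/C=C/C=C/c1ccccc1)C[C@]1(C)CC(C)(O[Si](C)(C)C(C)(C)C)OO1 | intermediate
20 | (5R)-3,5-dimethyl-5-[(2R,9E,11E)-2-methyl-12-phenyldodeca-9,11-dien-1-yl]-1,2-dioxolan-2-ium-2-ene (peroxycarbenium ion, paired with the IDPi anion) | C[C@H](CCCCCC/C=C/C=C/c1ccccc1)C[C@]1(C)CC(C)=[O+]O1 | intermediate
21 | methyl 2-[(3R,5R)-3,5-dimethyl-5-[(2R,9E,11E)-2-methyl-12-phenyldodeca-9,11-dien-1-yl]-1,2-dioxolan-3-yl]acetate | C[C@H](CCCCCC/C=C/C=C/c1ccccc1)C[C@]1(C)C[C@](C)(CC(=O)OC)OO1 | intermediate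
22 | lithium 2-[(3R,5R)-3,5-dimethyl-5-[(2R,9E,11E)-2-methyl-12-phenyldodeca-9,11-dien-1-yl]-1,2-dioxolan-3-yl]acetate | C[C@H](CCCCCC/C=C/C=C/c1ccccc1)C[C@]1(C)C[C@](C)(CC(=O)[O-])OO1.[Li+] | intermediate
23 | 2-[(3R,5R)-3,5-dimethyl-5-[(2R,9E,11E)-2-methyl-12-phenyldodeca-9,11-dien-1-yl]-1,2-dioxolan-3-yl]acetic acid | C[C@H](CCCCCC/C=C/C=C/c1ccccc1)C[C@]1(C)C[C@](C)(CC(=O)O)OO1 | target

## Step count and risks
Total steps: 8. Longest linear sequence: 8.

**Step 6 (new hydroperoxidation).**
- Risks: slow attack at the fully substituted β-carbon, E/Z leakage through the dienamine, and an unselective background addition.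
- Fallback, known chemistry, from 14 back to 17:
  - Copper-catalysed enantioselective conjugate borylation of 14 (B2pin2, CuCl, NaOtBu, chiral diphosphine, MeOH) gives the β-boryl ketone F1.
  - NaBO3 oxidation with retention gives the β-hydroxy ketone F2.
  - NaBH4 gives the 1,3-diol F3.
  - MsCl/Et3N selectively sulfonylates the secondary hydroxyl to the monomesylate F4.
  - KOtBu closes the oxetane F5 with retention at the tertiary carbon.
  - Ethereal H2O2 with catalytic TMSOTf opens the oxetane at the tertiary carbon with inversion to the hydroperoxy alcohol F6.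
  - Dess–Martin oxidation of the secondary alcohol gives 16, which closes to 17.

**Step 7 (new counteranion-controlled alkylation).**
- Risks: the chiral anion may not override the substrate bias, or the cation may fragment.
- Fallback, known chemistry, from 17 back to 21:
  - Ketalisation (MeOH, cat. TsOH) gives the 3-methoxydioxolane F7.
  - TiCl4 and 18 in CH2Cl2 at −78 °C give roughly equal amounts of 21 and its 3S epimer F8.
  - These are cis/trans ring diastereomers and are separated on silica gel, at the cost of about half the material.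

**Step 5 (enone geometry).**
- Risks: a poor E/Z ratio or competing Rupe-type dehydration would undermine step 6.
- Fallback from 10 back to 14:
  - Horner–Wadsworth–Emmons reaction with triethyl phosphonoacetate/NaH gives the ethyl E-enoate F9, and the minor Z ester is removed by chromatography.
  - MeNH(OMe)·HCl/i-PrMgCl gives the Weinreb amide F10.
  - MeMgBr gives geometrically pure 14.

## Further compounds
F1 | step 6 | (4R,6R,13E,15E)-4,6-dimethyl-16-phenyl-4-(4,4,5,5-tetramethyl-1,3,2-dioxaborolan-2-yl)hexadeca-13,15-dien-2-one | C[C@H](CCCCCC/C=C/C=C/c1ccccc1)C[C@@](B1OC(C)(C)C(C)(C)O1)(C)CC(C)=O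
F2 | step 6 | (4S,6R,13E,15E)-4-hydroxy-4,6-dimethyl-16-phenylhexadeca-13,15-dien-2-one | C[C@H](CCCCCC/C=C/C=C/c1ccccc1)C[C@@](O)(C)CC(C)=O
F3 | step 6 | (4S,6R,13E,15E)-4,6-dimethyl-16-phenylhexadeca-13,15-diene-2,4-diol (C2 epimers) | C[C@H](CCCCCC/C=C/C=C/c1ccccc1)C[C@@](O)(C)CC(C)O
F4 | step 6 | (4S,6R,13E,15E)-4-hydroxy-4,6-dimethyl-16-phenylhexadeca-13,15-dien-2-yl methanesulfonate (C2 epimers) | C[C@H](CCCCCC/C=C/C=C/c1ccccc1)C[C@@](O)(C)CC(C)OS(C)(=O)=O
F5 | step 6 | (2S)-2,4-dimethyl-2-[(2R,9E,11E)-2-methyl-12-phenyldodeca-9,11-dien-1-yl]oxetane (C4 epimers) | C[C@H](CCCCCC/C=C/C=C/c1ccccc1)C[C@@]1(C)CC(C)O1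
F6 | step 6 | (4R,6R,13E,15E)-4-hydroperoxy-4,6-dimethyl-16-phenylhexadeca-13,15-dien-2-ol (C2 epimers) | C[C@H](CCCCCC/C=C/C=C/c1ccccc1)C[C@](OO)(C)CC(C)O
F7 | step 7 | (5R)-3-methoxy-3,5-dimethyl-5-[(2R,9E,11E)-2-methyl-12-phenyldodeca-9,11-dien-1-yl]-1,2-dioxolane (C3 anomers) | C[C@H](CCCCCC/C=C/C=C/c1ccccc1)C[C@]1(C)CC(C)(OC)OO1
F8 | step 7 | methyl 2-[(3S,5R)-3,5-dimethyl-5-[(2R,9E,11E)-2-methyl-12-phenyldodeca-9,11-dien-1-yl]-1,2-dioxolan-3-yl]acetate | C[C@H](CCCCCC/C=C/C=C/c1ccccc1)C[C@]1(C)C[C@@](C)(CC(=O)OC)OO1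
F9 | step 5 | ethyl (2E,5R,12E,14E)-3,5-dimethyl-15-phenylpentadeca-2,12,14-trienoate | C[C@H](CCCCCC/C=C/C=C/c1ccccc1)C/C(C)=C/C(=O)OCC
F10 | step 5 | (2E,5R,12E,14E)-N-methoxy-N,3,5-trimethyl-15-phenylpentadeca-2,12,14-trienamide | C[C@H](CCCCCC/C=C/C=C/c1ccccc1)C/C(C)=C/C(=O)N(C)OC
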